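**Plan**

- Retrosynthesis: the four silyl ethers come off last. The oxolane C5 methylene goes back to a lactone carbonyl, the C4–OH bond to an enolate oxidation, the C3–H and C4–H bonds to a hydrogenation, and the C3 CH2OH to a vinyl group.
- Enabling feature: oxolane atoms O1, C2 (aryl), C3 (CH2OH), C4 (C(OH)CH2Ar) and C5 are those of a 5-aryl-furan-2(5H)-one with C3=C4 as a tetrasubstituted alkene and C5 as carbonyl, so C2 is the only centre the ring has to start with.
- That butenolide is cut at C3–vinyl, C4–C5 and O1–C5 into an (aryl)(3-arylprop-1-ynyl)carbinol, CH2=CHMgCl and CO2. The carbinol is cut at C2–C(alkyne) into a dihydrobenzofuran-5-carbaldehyde and a 3-arylpropyne, and the dihydrofuran ring at its C2–C3 bond (carbene C–H insertion).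
- Forward: the iodovanillate supplies ring A, the dihydrofuran ring closes in step 7, aldehyde and alkyne are joined in step 13, the lactone ring closes in step 14 and is reduced to the oxolane in steps 20 and 21.
- Stereochemistry: the cis-dihydrobenzofuran pair comes from a chiral dirhodium carboxylate, the C2 carbinol from a BINOL–titanium alkynylation, C3 from hydrogenation anti to the C2 aryl group, and C4 from enolate hydroxylation anti to the C3 and C2 substituents.

Key step: step 14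

Assumption: Rh2(S-PTTL)4 (step 7) and (R)-BINOL (step 13) are taken to give the (2R,3S)-ester and the (S)-carbinol; if either sense proves opposite, the mirror-image catalyst is used and nothing else changes.

Abbreviations in names: ArS = 3-methoxy-4-(triisopropylsilyloxy)phenyl; DBF = (2R,3R)-3-[(tert-butyldimethylsilyloxy)methyl]-7-methoxy-2-ArS-2,3-dihydro-1-benzofuran-5-yl (2,3-cis); TBS = tert-butyldimethylsilyl. In the Why lines C2–C5 are the locants of the final oxolane (O1, C2 aryl, C3 CH2O, C4 benzyl carbinol, C5); systematic names keep their own locants.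

**Route**

Step 1
Reactants: 1 vanillin
Product: 2 3-methoxy-4-(triisopropylsilyloxy)benzaldehyde
Conditions: i-Pr3SiCl, imidazole, DMF, rt
Reagents that add atoms: chlorotriisopropylsilane, CC(C)[Si](Cl)(C(C)C)C(C)C
Why: Imidazole-mediated O-silylation of the phenol, the triisopropylsilyl ether being chosen because it should withstand the Grignard, amide-base and hydride steps and fall to fluoride in the last step.

Step 2
Reactants: 2 3-methoxy-4-(triisopropylsilyloxy)benzaldehyde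
Product: 3 [3-methoxy-4-(triisopropylsilyloxy)phenyl]methanol
Conditions: NaBH4, MeOH/THF, 0 °C
Reagents that add atoms: none
Why: NaBH4 reduction of the aryl aldehyde to the benzylic alcohol, which at 0 °C should leave the aryl silyl ether untouched.

Step 3
Reactants: 3 [3-methoxy-4-(triisopropylsilyloxy)phenyl]methanol
Product: 4 4-(bromomethyl)-2-methoxy-1-(triisopropylsilyloxy)benzene
Conditions: CBr4, PPh3, CH2Cl2, 0 °C
Reagents that add atoms: carbon tetrabromide, BrC(Br)(Br)Br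
Why: Appel reaction, which converts the benzylic alcohol into the bromide under neutral conditions that spare the silyl ether.

Step 4
Reactants: 5 methyl 4-hydroxy-3-iodo-5-methoxybenzoate; 4 4-(bromomethyl)-2-methoxy-1-(triisopropylsilyloxy)benzene
Product: 6 methyl 3-iodo-5-methoxy-4-(ArS-methoxy)benzoate
Conditions: K2CO3, acetone, 50 °C
Reagents that add atoms: none
Why: Williamson etherification of the phenoxide of 5 with the reactive benzylic bromide, which places the future C2 carbon of the dihydrofuran ring on the phenol oxygen.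

Step 5
Reactants: 6 methyl 3-iodo-5-methoxy-4-(ArS-methoxy)benzoate
Product: 7 methyl 3-methoxy-5-(2-methoxy-2-oxoethyl)-4-(ArS-methoxy)benzoate
Conditions: BrZnCH2CO2Me (1.5 equiv, from BrCH2CO2Me and Zn), Pd2(dba)3 (2.5 mol %), XPhos (6 mol %), THF, 60 °C
Reagents that add atoms: (2-methoxy-2-oxoethyl)zinc bromide, COC(=O)C[Zn]Br (made from methyl bromoacetate, COC(=O)CBr, and Zn)
Why: Palladium-catalysed Reformatsky–Negishi α-arylation, in which zerovalent palladium inserts into the only C–halogen bond, the zinc ester enolate transmetalates and reductive elimination gives the arylacetate without touching the benzoate or the silyl ether.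

Step 6
Reactants: 7 methyl 3-methoxy-5-(2-methoxy-2-oxoethyl)-4-(ArS-methoxy)benzoate
Product: 8 methyl 3-(1-diazo-2-methoxy-2-oxoethyl)-5-methoxy-4-(ArS-methoxy)benzoate
Conditions: 4-acetamidobenzenesulfonyl azide, DBU, MeCN, 0 °C to rt
Reagents that add atoms: 4-acetamidobenzenesulfonyl azide, CC(=O)Nc1ccc(cc1)S(=O)(=O)N=[N+]=[N-]
Why: Regitz diazo transfer from the sulfonyl azide to the DBU-generated arylacetate enolate, the standard entry to aryldiazoacetates.

Step 7
Reactants: 8 methyl 3-(1-diazo-2-methoxy-2-oxoethyl)-5-methoxy-4-(ArS-methoxy)benzoate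
Product: 9 dimethyl (2R,3S)-7-methoxy-2-ArS-2,3-dihydro-1-benzofuran-3,5-dicarboxylate (2,3-cis)
Conditions: Rh2(S-PTTL)4 (dirhodium tetrakis[N-phthaloyl-(S)-tert-leucinate], 1 mol %), toluene, −78 °C
Reagents that add atoms: none
Why: Dirhodium-carbenoid 1,5 C–H insertion into the ether-activated benzylic C–H bond closes the five-membered dihydrofuran ring, the bulky chiral carboxylate catalyst being expected to give the kinetic 2,3-cis product and to fix both new centres (C2 R, C3 S) by catalyst control.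

Step 8
Reactants: 9 dimethyl (2R,3S)-7-methoxy-2-ArS-2,3-dihydro-1-benzofuran-3,5-dicarboxylate
Product: 10 [(2R,3R)-7-methoxy-2-ArS-2,3-dihydro-1-benzofuran-3,5-diyl]dimethanol
Conditions: i-Bu2AlH (5 equiv), CH2Cl2, −78 to 0 °C; aq. KNaC4H4O6
Reagents that add atoms: none
Why: Hydride reduction of both esters with i-Bu2AlH, a non-basic reagent that should not epimerise the C3 centre next to the former ester (its label changes from S to R only because the substituent ranking changes).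

Step 9
Reactants: 10 [(2R,3R)-7-methoxy-2-ArS-2,3-dihydro-1-benzofuran-3,5-diyl]dimethanol
Product: 11 (2R,3R)-3-(hydroxymethyl)-7-methoxy-2-ArS-2,3-dihydro-1-benzofuran-5-carbaldehyde
Conditions: MnO2 (15 equiv), CH2Cl2, rt
Reagents that add atoms: none
Why: MnO2 oxidation, which is selective for the benzylic alcohol over the aliphatic primary alcohol.

Step 10
Reactants: 11 (2R,3R)-3-(hydroxymethyl)-7-methoxy-2-ArS-2,3-dihydro-1-benzofuran-5-carbaldehyde
Product: 12 (2R,3R)-3-[(tert-butyldimethylsilyloxy)methyl]-7-methoxy-2-ArS-2,3-dihydro-1-benzofuran-5-carbaldehyde (DBF–CHO)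
Conditions: t-BuMe2SiCl, imidazole, CH2Cl2, rt
Reagents that add atoms: tert-butylchlorodimethylsilane, CC(C)(C)[Si](C)(C)Cl
Why: Imidazole-mediated silylation of the remaining primary alcohol, needed because a free hydroxyl would quench the zinc and magnesium reagents that follow.

Step 11
Reactants: 13 ethynyltrimethylsilane; 4 4-(bromomethyl)-2-methoxy-1-(triisopropylsilyloxy)benzene
Product: 15 trimethyl(3-ArS-prop-1-yn-1-yl)silane, via (trimethylsilylethynyl)magnesium bromide 14 (not isolated)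
Conditions: EtMgBr, THF, 0 to 40 °C; then 4, CuBr·SMe2 (10 mol %), 60 °C
Reagents that add atoms: none
Why: Copper-catalysed sp–sp3 coupling of the alkynyl Grignard reagent with the benzylic bromide, the trimethylsilyl cap preventing a second benzylation.

Step 12
Reactants: 15 trimethyl(3-ArS-prop-1-yn-1-yl)silane
Product: 16 2-methoxy-4-(prop-2-yn-1-yl)-1-(triisopropylsilyloxy)benzene
Conditions: K2CO3 (0.2 equiv), MeOH/THF, 0 °C, short reaction time
Reagents that add atoms: none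
Why: Methoxide-catalysed protodesilylation of the alkynyl C–Si bond, run cold and briefly so that the aryl silyl ether and the propargylic CH2 (prone to allene formation) are not affected.

Step 13
Reactants: 16 2-methoxy-4-(prop-2-yn-1-yl)-1-(triisopropylsilyloxy)benzene; 12 DBF–CHO
Product: 18 (1S)-1-DBF-4-ArS-but-2-yn-1-ol, via alkynyl(ethyl)zinc 17 (not isolated)
Conditions: 16 (2 equiv), ZnEt2 (2 equiv), Cy2NH (5 mol %), (R)-BINOL (20 mol %), Et2O, rt; Ti(OiPr)4 (50 mol %); then 12, rt; aq. NH4Cl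
Reagents that add atoms: none
Why: BINOL–titanium-catalysed enantioselective addition of an alkynylzinc reagent to an aryl aldehyde, in which the (R)-BINOL–titanium complex is expected to expose one aldehyde face and set the carbinol (future C2) as S by catalyst control, the remote dihydrobenzofuran centres having little influence.

Step 14
Reactants: 18 (1S)-1-DBF-4-ArS-but-2-yn-1-ol; 19 vinylmagnesium chloride; 20 carbon dioxide
Product: 23 (5S)-5-DBF-4-ethenyl-3-(ArS-methyl)furan-2(5H)-one, via oxamagnesacycle 21 (not isolated), via Z-hydroxy acid 22 (not isolated)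
Conditions: CH2=CHMgCl (4 equiv), THF, 65 °C; CO2 (1 atm), 0 °C to rt; 10% aq. citric acid, 0 °C
Reagents that add atoms: vinylmagnesium chloride (19), C=C[Mg]Cl; carbon dioxide (20), O=C=O
Why: One equivalent of CH2=CHMgCl deprotonates the carbinol (ethene is lost) and the magnesium alkoxide then guides a second equivalent so that vinyl adds to the proximal alkyne carbon and magnesium to the distal one from opposite sides, an anti-carbomagnesiation that gives the five-membered 2,5-dihydro-1,2-oxamagnesole 21 and the C3–vinyl bond. CO2 inserts into the alkenyl C–Mg bond to form C4–C5, and because the carboxylate sits cis to the carbinol, mild acid closes the lactone by attack of the hydroxyl oxygen on the carboxyl carbon, a 5-exo-trig closure that forms O1–C5. The closest known reaction type is the magnesium-mediated anti-carbometallation of propargylic alcohols with vinyl Grignard reagents followed by CO2 trapping to give α,β-disubstituted butenolides. No new stereocentre is formed, and the C2 carbinol centre is retained because only its O–H bond reacts. The step needs proximal regioselectivity and anti stereoselectivity, both secured by chelation in the alkoxide, and it needs the benzylic propargylic CH2 and the acid-sensitive p-alkoxybenzylic carbinol to survive, for which the weakly basic Grignard reagent and a citric acid work-up at 0 °C are chosen.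

Step 15
Reactants: 23 (5S)-5-DBF-4-ethenyl-3-(ArS-methyl)furan-2(5H)-one
Product: 25 (2S)-2-DBF-4-(ArS-methyl)-5-oxo-2,5-dihydrofuran-3-carbaldehyde, via vicinal diol 24 (not isolated)
Conditions: OsO4 (2 mol %), NaIO4 (4 equiv), 2,6-lutidine, dioxane/H2O, rt
Reagents that add atoms: osmium tetroxide, O=[Os](=O)(=O)=O; sodium periodate (terminal oxidant that restores the oxygen on osmium), [Na+].[O-]I(=O)(=O)=O
Why: Lemieux–Johnson oxidation, in which OsO4 dihydroxylates the terminal vinyl group much faster than the tetrasubstituted ester-conjugated ring alkene and NaIO4 cleaves the diol to the aldehyde while returning the osmium to OsO4.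

Step 16
Reactants: 25 (2S)-2-DBF-4-(ArS-methyl)-5-oxo-2,5-dihydrofuran-3-carbaldehyde
Product: 26 (5S)-5-DBF-4-(hydroxymethyl)-3-(ArS-methyl)furan-2(5H)-one
Conditions: NaBH4, CeCl3·7H2O, MeOH/THF, −78 °C; AcOH quench
Reagents that add atoms: none
Why: Luche reduction, giving clean 1,2-reduction of the conjugated aldehyde at −78 °C, with an acetic acid quench so that the C2–H does not epimerise and the new alkoxide does not translactonise.

Step 17
Reactants: 26 (5S)-5-DBF-4-(hydroxymethyl)-3-(ArS-methyl)furan-2(5H)-one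
Product: 27 (5S)-4-[(tert-butyldimethylsilyloxy)methyl]-5-DBF-3-(ArS-methyl)furan-2(5H)-one
Conditions: t-BuMe2SiOTf, 2,6-lutidine, CH2Cl2, −78 °C
Reagents that add atoms: tert-butyldimethylsilyl trifluoromethanesulfonate, CC(C)(C)[Si](C)(C)OS(=O)(=O)C(F)(F)F
Why: Silylation with a silyl triflate and 2,6-lutidine, fast and non-nucleophilic, which blocks the hydroxymethyl group before it can attack the lactone carbonyl.

Step 18
Reactants: 27 (5S)-4-[(tert-butyldimethylsilyloxy)methyl]-5-DBF-3-(ArS-methyl)furan-2(5H)-one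
Product: 28 (3R,4R,5R)-4-[(tert-butyldimethylsilyloxy)methyl]-5-DBF-3-(ArS-methyl)oxolan-2-one (all-cis)
Conditions: H2 (4 atm), 5% Rh/Al2O3, EtOAc, rt
Reagents that add atoms: none
Why: Heterogeneous syn hydrogenation of the tetrasubstituted butenolide alkene over Rh/Al2O3, both hydrogens adding to the ring face opposite the C2 aryl group so that C3 (CH2OTBS cis to aryl) and the temporary C4 centre are set by substrate control, rhodium being chosen because it is a poor catalyst for benzylic C–O hydrogenolysis.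

Step 19
Reactants: 28 (3R,4R,5R)-4-[(tert-butyldimethylsilyloxy)methyl]-5-DBF-3-(ArS-methyl)oxolan-2-one
Product: 30 (3S,4R,5R)-4-[(tert-butyldimethylsilyloxy)methyl]-5-DBF-3-hydroxy-3-(ArS-methyl)oxolan-2-one, via potassium enolate 29 (not isolated)
Conditions: KN(SiMe3)2, THF, −78 °C; 2-(phenylsulfonyl)-3-phenyloxaziridine, −78 °C; aq. NH4Cl
Reagents that add atoms: 2-(phenylsulfonyl)-3-phenyloxaziridine, O=S(=O)(c1ccccc1)N1OC1c1ccccc1
Why: Davis enolate oxidation, in which the oxaziridine transfers oxygen to the enolate face opposite the cis-disposed C3 CH2OTBS and C2 aryl groups, so that C4 is set with OH trans to them and benzyl cis to CH2OTBS (substrate control).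

Step 20
Reactants: 30 (3S,4R,5R)-4-[(tert-butyldimethylsilyloxy)methyl]-5-DBF-3-hydroxy-3-(ArS-methyl)oxolan-2-one
Product: 31 (3S,4R,5R)-4-[(tert-butyldimethylsilyloxy)methyl]-5-DBF-3-(ArS-methyl)oxolane-2,3-diol (lactol; both C2 anomers)
Conditions: i-Bu2AlH (3 equiv), CH2Cl2, −78 °C; aq. KNaC4H4O6
Reagents that add atoms: none
Why: Partial reduction of the lactone by i-Bu2AlH at −78 °C, where the aluminium hemiacetal is stable and collapses to the lactol only on work-up (one equivalent is consumed by the tertiary hydroxyl).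

Step 21
Reactants: 31 (3S,4R,5R)-4-[(tert-butyldimethylsilyloxy)methyl]-5-DBF-3-(ArS-methyl)oxolane-2,3-diol
Product: 32 (3S,4R,5R)-4-[(tert-butyldimethylsilyloxy)methyl]-5-DBF-3-(ArS-methyl)oxolan-3-ol
Conditions: Et3SiH (5 equiv), BF3·OEt2 (2 equiv), CH2Cl2, −78 °C; aq. NaHCO3
Reagents that add atoms: none
Why: Ionic hydrogenation of the lactol (reductive deoxygenation through the cyclic oxocarbenium ion with Et3SiH as hydride donor), which creates no stereocentre and at −78 °C should outpace ionisation of the benzylic C–O bonds.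

Step 22
Reactants: 32 (3S,4R,5R)-4-[(tert-butyldimethylsilyloxy)methyl]-5-DBF-3-(ArS-methyl)oxolan-3-ol
Product: 33 (3S,4R,5R)-5-[(2R,3R)-2-(4-hydroxy-3-methoxyphenyl)-3-(hydroxymethyl)-7-methoxy-2,3-dihydro-1-benzofuran-5-yl]-3-[(4-hydroxy-3-methoxyphenyl)methyl]-4-(hydroxymethyl)oxolan-3-ol (CNP0284796.1)
Conditions: Bu4NF (6 equiv), AcOH (6 equiv), THF, 0 °C to rt
Reagents that add atoms: none
Why: Fluoride-mediated cleavage of the two aryl and two alkyl silyl ethers, buffered with acetic acid so that the liberated phenoxide does not open the cis-dihydrobenzofuran through a quinone methide.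

**Compound list**

1 | vanillin (4-hydroxy-3-methoxybenzaldehyde) | O=Cc1ccc(O)c(OC)c1 | starting material
2 | 3-methoxy-4-(triisopropylsilyloxy)benzaldehyde | O=Cc1ccc(O[Si](C(C)C)(C(C)C)C(C)C)c(OC)c1 | intermediate
3 | [3-methoxy-4-(triisopropylsilyloxy)phenyl]methanol | OCc1ccc(O[Si](C(C)C)(C(C)C)C(C)C)c(OC)c1 | intermediate
4 | 4-(bromomethyl)-2-methoxy-1-(triisopropylsilyloxy)benzene | BrCc1ccc(O[Si](C(C)C)(C(C)C)C(C)C)c(OC)c1 | intermediate
5 | methyl 4-hydroxy-3-iodo-5-methoxybenzoate | COC(=O)c1cc(I)c(O)c(OC)c1 | starting material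
6 | methyl 3-iodo-5-methoxy-4-(ArS-methoxy)benzoate | COC(=O)c1cc(I)c(OCc2ccc(O[Si](C(C)C)(C(C)C)C(C)C)c(OC)c2)c(OC)c1 | intermediate
7 | methyl 3-methoxy-5-(2-methoxy-2-oxoethyl)-4-(ArS-methoxy)benzoate | COC(=O)Cc1cc(C(=O)OC)cc(OC)c1OCc1ccc(O[Si](C(C)C)(C(C)C)C(C)C)c(OC)c1 | intermediate
8 | methyl 3-(1-diazo-2-methoxy-2-oxoethyl)-5-methoxy-4-(ArS-methoxy)benzoate | COC(=O)C(=[N+]=[N-])c1cc(C(=O)OC)cc(OC)c1OCc1ccc(O[Si](C(C)C)(C(C)C)C(C)C)c(OC)c1 | intermediate
9 | dimethyl (2R,3S)-7-methoxy-2-ArS-2,3-dihydro-1-benzofuran-3,5-dicarboxylate (2,3-cis) | COC(=O)c1cc(OC)c2c(c1)[C@H](C(=O)OC)[C@H](c1ccc(O[Si](C(C)C)(C(C)C)C(C)C)c(OC)c1)O2 | intermediate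
10 | [(2R,3R)-7-methoxy-2-ArS-2,3-dihydro-1-benzofuran-3,5-diyl]dimethanol | OCc1cc(OC)c2c(c1)[C@H](CO)[C@H](c1ccc(O[Si](C(C)C)(C(C)C)C(C)C)c(OC)c1)O2 | intermediate
11 | (2R,3R)-3-(hydroxymethyl)-7-methoxy-2-ArS-2,3-dihydro-1-benzofuran-5-carbaldehyde | O=Cc1cc(OC)c2c(c1)[C@H](CO)[C@H](c1ccc(O[Si](C(C)C)(C(C)C)C(C)C)c(OC)c1)O2 | intermediate
12 | (2R,3R)-3-[(tert-butyldimethylsilyloxy)methyl]-7-methoxy-2-ArS-2,3-dihydro-1-benzofuran-5-carbaldehyde (DBF–CHO) | O=Cc1cc(OC)c2c(c1)[C@H](CO[Si](C)(C)C(C)(C)C)[C@H](c1ccc(O[Si](C(C)C)(C(C)C)C(C)C)c(OC)c1)O2 | intermediate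
13 | ethynyltrimethylsilane | C#C[Si](C)(C)C | starting material
14 | (trimethylsilylethynyl)magnesium bromide | C[Si](C)(C)C#C[Mg]Br | intermediate (not isolated)
15 | trimethyl(3-ArS-prop-1-yn-1-yl)silane | C[Si](C)(C)C#CCc1ccc(O[Si](C(C)C)(C(C)C)C(C)C)c(OC)c1 | intermediate
16 | 2-methoxy-4-(prop-2-yn-1-yl)-1-(triisopropylsilyloxy)benzene | C#CCc1ccc(O[Si](C(C)C)(C(C)C)C(C)C)c(OC)c1 | intermediate
17 | ethyl(3-ArS-prop-1-yn-1-yl)zinc | CC[Zn]C#CCc1ccc(O[Si](C(C)C)(C(C)C)C(C)C)c(OC)c1 | intermediate (not isolated)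
18 | (1S)-1-DBF-4-ArS-but-2-yn-1-ol | O[C@@H](c1cc(OC)c2c(c1)[C@H](CO[Si](C)(C)C(C)(C)C)[C@H](c1ccc(O[Si](C(C)C)(C(C)C)C(C)C)c(OC)c1)O2)C#CCc1ccc(O[Si](C(C)C)(C(C)C)C(C)C)c(OC)c1 | intermediate
19 | vinylmagnesium chloride | C=C[Mg]Cl | starting material
20 | carbon dioxide | O=C=O | starting material
21 | (5S)-5-DBF-4-ethenyl-3-(ArS-methyl)-2,5-dihydro-1,2-oxamagnesole | C=CC1=C(Cc2ccc(O[Si](C(C)C)(C(C)C)C(C)C)c(OC)c2)[Mg]O[C@H]1c1cc(OC)c2c(c1)[C@H](CO[Si](C)(C)C(C)(C)C)[C@H](c1ccc(O[Si](C(C)C)(C(C)C)C(C)C)c(OC)c1)O2 | intermediate (not isolated)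
22 | (2Z,4S)-2-(ArS-methyl)-4-DBF-3-ethenyl-4-hydroxybut-2-enoic acid | OC(=O)/C(Cc1ccc(O[Si](C(C)C)(C(C)C)C(C)C)c(OC)c1)=C(/C=C)[C@@H](O)c1cc(OC)c2c(c1)[C@H](CO[Si](C)(C)C(C)(C)C)[C@H](c1ccc(O[Si](C(C)C)(C(C)C)C(C)C)c(OC)c1)O2 | intermediate (not isolated)
23 | (5S)-5-DBF-4-ethenyl-3-(ArS-methyl)furan-2(5H)-one | O=C1O[C@@H](c2cc(OC)c3c(c2)[C@H](CO[Si](C)(C)C(C)(C)C)[C@H](c2ccc(O[Si](C(C)C)(C(C)C)C(C)C)c(OC)c2)O3)C(C=C)=C1Cc1ccc(O[Si](C(C)C)(C(C)C)C(C)C)c(OC)c1 | intermediate
24 | (5S)-5-DBF-4-(1,2-dihydroxyethyl)-3-(ArS-methyl)furan-2(5H)-one (both side-chain epimers) | O=C1O[C@@H](c2cc(OC)c3c(c2)[C@H](CO[Si](C)(C)C(C)(C)C)[C@H](c2ccc(O[Si](C(C)C)(C(C)C)C(C)C)c(OC)c2)O3)C(C(O)CO)=C1Cc1ccc(O[Si](C(C)C)(C(C)C)C(C)C)c(OC)c1 | intermediate (not isolated)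
25 | (2S)-2-DBF-4-(ArS-methyl)-5-oxo-2,5-dihydrofuran-3-carbaldehyde | O=C1O[C@@H](c2cc(OC)c3c(c2)[C@H](CO[Si](C)(C)C(C)(C)C)[C@H](c2ccc(O[Si](C(C)C)(C(C)C)C(C)C)c(OC)c2)O3)C(C=O)=C1Cc1ccc(O[Si](C(C)C)(C(C)C)C(C)C)c(OC)c1 | intermediate
26 | (5S)-5-DBF-4-(hydroxymethyl)-3-(ArS-methyl)furan-2(5H)-one | O=C1O[C@@H](c2cc(OC)c3c(c2)[C@H](CO[Si](C)(C)C(C)(C)C)[C@H](c2ccc(O[Si](C(C)C)(C(C)C)C(C)C)c(OC)c2)O3)C(CO)=C1Cc1ccc(O[Si](C(C)C)(C(C)C)C(C)C)c(OC)c1 | intermediate
27 | (5S)-4-[(tert-butyldimethylsilyloxy)methyl]-5-DBF-3-(ArS-methyl)furan-2(5H)-one | O=C1O[C@@H](c2cc(OC)c3c(c2)[C@H](CO[Si](C)(C)C(C)(C)C)[C@H](c2ccc(O[Si](C(C)C)(C(C)C)C(C)C)c(OC)c2)O3)C(CO[Si](C)(C)C(C)(C)C)=C1Cc1ccc(O[Si](C(C)C)(C(C)C)C(C)C)c(OC)c1 | intermediate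
28 | (3R,4R,5R)-4-[(tert-butyldimethylsilyloxy)methyl]-5-DBF-3-(ArS-methyl)oxolan-2-one (all-cis) | O=C1O[C@@H](c2cc(OC)c3c(c2)[C@H](CO[Si](C)(C)C(C)(C)C)[C@H](c2ccc(O[Si](C(C)C)(C(C)C)C(C)C)c(OC)c2)O3)[C@@H](CO[Si](C)(C)C(C)(C)C)[C@H]1Cc1ccc(O[Si](C(C)C)(C(C)C)C(C)C)c(OC)c1 | intermediate
29 | potassium (4R,5R)-4-[(tert-butyldimethylsilyloxy)methyl]-5-DBF-3-(ArS-methyl)-4,5-dihydrofuran-2-olate | [K+].[O-]C1=C(Cc2ccc(O[Si](C(C)C)(C(C)C)C(C)C)c(OC)c2)[C@H](CO[Si](C)(C)C(C)(C)C)[C@H](c2cc(OC)c3c(c2)[C@H](CO[Si](C)(C)C(C)(C)C)[C@H](c2ccc(O[Si](C(C)C)(C(C)C)C(C)C)c(OC)c2)O3)O1 | intermediate (not isolated)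
30 | (3S,4R,5R)-4-[(tert-butyldimethylsilyloxy)methyl]-5-DBF-3-hydroxy-3-(ArS-methyl)oxolan-2-one | O=C1O[C@@H](c2cc(OC)c3c(c2)[C@H](CO[Si](C)(C)C(C)(C)C)[C@H](c2ccc(O[Si](C(C)C)(C(C)C)C(C)C)c(OC)c2)O3)[C@@H](CO[Si](C)(C)C(C)(C)C)[C@@]1(O)Cc1ccc(O[Si](C(C)C)(C(C)C)C(C)C)c(OC)c1 | intermediate
31 | (3S,4R,5R)-4-[(tert-butyldimethylsilyloxy)methyl]-5-DBF-3-(ArS-methyl)oxolane-2,3-diol (both C2 anomers) | OC1O[C@@H](c2cc(OC)c3c(c2)[C@H](CO[Si](C)(C)C(C)(C)C)[C@H](c2ccc(O[Si](C(C)C)(C(C)C)C(C)C)c(OC)c2)O3)[C@@H](CO[Si](C)(C)C(C)(C)C)[C@@]1(O)Cc1ccc(O[Si](C(C)C)(C(C)C)C(C)C)c(OC)c1 | intermediate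
32 | (3S,4R,5R)-4-[(tert-butyldimethylsilyloxy)methyl]-5-DBF-3-(ArS-methyl)oxolan-3-ol | C1O[C@@H](c2cc(OC)c3c(c2)[C@H](CO[Si](C)(C)C(C)(C)C)[C@H](c2ccc(O[Si](C(C)C)(C(C)C)C(C)C)c(OC)c2)O3)[C@@H](CO[Si](C)(C)C(C)(C)C)[C@@]1(O)Cc1ccc(O[Si](C(C)C)(C(C)C)C(C)C)c(OC)c1 | intermediate
33 | (3S,4R,5R)-5-[(2R,3R)-2-(4-hydroxy-3-methoxyphenyl)-3-(hydroxymethyl)-7-methoxy-2,3-dihydro-1-benzofuran-5-yl]-3-[(4-hydroxy-3-methoxyphenyl)methyl]-4-(hydroxymethyl)oxolan-3-ol | COc1cc(C[C@@]2(O)CO[C@@H](c3cc(OC)c4c(c3)[C@H](CO)[C@H](c3ccc(O)c(OC)c3)O4)[C@H]2CO)ccc1O | target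

**Step count and risks**

Total step count: 22. Longest linear sequence: 20 steps (steps 1–10, then 13–22, from vanillin); the alkyne branch (steps 11 and 12) joins at step 13.

Steps most likely to fail:

Step 14. The Grignard reagent may metalate the doubly activated benzylic propargylic CH2 (propargyl–allenyl isomerisation) faster than it adds, or the addition may stall at the crowded secondary alkoxide. On acidification the p-alkoxybenzylic carbinol may also ionise and lose its configuration. The fallback builds the same butenolide by conjugate addition instead. It sets out from aldehyde 12, which is alkynylated with methyl propiolate under the BINOL/Ti(OiPr)4/ZnEt2 conditions of step 13 to give methyl (4S)-4-DBF-4-hydroxybut-2-ynoate F1. Syn-carbocupration of F1 with (CH2=CH)2CuLi at −78 °C places vinyl on the carbon next to the carbinol, and the resulting α-alkenylcopper is alkylated with bromide 4 to give methyl (2Z,4S)-2-(ArS-methyl)-4-DBF-3-ethenyl-4-hydroxybut-2-enoate F2. Its ester is cis to the carbinol, so it lactonises with loss of methanol, and the route is rejoined at butenolide 23.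

Step 18. Uptake of hydrogen by the hindered tetrasubstituted alkene may be slow enough for arene saturation, hydrogenolysis of the benzylic lactone C–O bond, or migration of the double bond toward the aryl group (which would erase C2) to compete. The fallback sets out from 27 and uses conjugate reduction with NaBH4 and NiCl2·6H2O in MeOH at 0 °C. Hydride should reach the β-carbon from the face opposite the aryl group, giving the lactone (3RS,4R,5R)-4-[(tert-butyldimethylsilyloxy)methyl]-5-DBF-3-(ArS-methyl)oxolan-2-one F3 as a mixture at the α-carbon only. That centre is planarised in step 19, so both epimers converge on enolate 29 and the route is rejoined at 30.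

Step 21. BF3 may ionise the benzylic C2–O bond of the new oxolane or the benzylic C–O bond of the dihydrobenzofuran, epimerising either cis array to trans, or the α-hydroxy oxocarbenium ion may suffer a 1,2-benzyl shift. The fallback avoids acid. It sets out from hydroxy lactone 30, which LiBH4 in THF reduces to the triol (configuration of 30) F4. Bu2SnO-catalysed tosylation (TsCl, Et3N) selects the primary hydroxyl of the 1,2-diol and gives the primary tosylate F5. KOt-Bu then closes the ring by attack of the C2 alkoxide on the CH2 carbon, directly or through the 2,2-disubstituted epoxide F6 (5-exo-tet opening at its CH2 terminus). The C2–O bond is never broken, and the route is rejoined at 32.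

**Further compounds**

F1 | step 14 | methyl (4S)-4-DBF-4-hydroxybut-2-ynoate | O[C@@H](c1cc(OC)c2c(c1)[C@H](CO[Si](C)(C)C(C)(C)C)[C@H](c1ccc(O[Si](C(C)C)(C(C)C)C(C)C)c(OC)c1)O2)C#CC(=O)OC
F2 | step 14 | methyl (2Z,4S)-2-(ArS-methyl)-4-DBF-3-ethenyl-4-hydroxybut-2-enoate | COC(=O)/C(Cc1ccc(O[Si](C(C)C)(C(C)C)C(C)C)c(OC)c1)=C(/C=C)[C@@H](O)c1cc(OC)c2c(c1)[C@H](CO[Si](C)(C)C(C)(C)C)[C@H](c1ccc(O[Si](C(C)C)(C(C)C)C(C)C)c(OC)c1)O2
F3 | step 18 | (3RS,4R,5R)-4-[(tert-butyldimethylsilyloxy)methyl]-5-DBF-3-(ArS-methyl)oxolan-2-one (28 and its C3 epimer) | O=C1O[C@@H](c2cc(OC)c3c(c2)[C@H](CO[Si](C)(C)C(C)(C)C)[C@H](c2ccc(O[Si](C(C)C)(C(C)C)C(C)C)c(OC)c2)O3)[C@@H](CO[Si](C)(C)C(C)(C)C)C1Cc1ccc(O[Si](C(C)C)(C(C)C)C(C)C)c(OC)c1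
F4 | step 21 | 2-(ArS-methyl)-3-[(tert-butyldimethylsilyloxy)methyl]-4-DBF-butane-1,2,4-triol (configuration of 30) | O[C@@H](c1cc(OC)c2c(c1)[C@H](CO[Si](C)(C)C(C)(C)C)[C@H](c1ccc(O[Si](C(C)C)(C(C)C)C(C)C)c(OC)c1)O2)[C@@H](CO[Si](C)(C)C(C)(C)C)[C@@](CO)(O)Cc1ccc(O[Si](C(C)C)(C(C)C)C(C)C)c(OC)c1
F5 | step 21 | 1-O-(4-methylbenzenesulfonyl) derivative of triol F4 | O[C@@H](c1cc(OC)c2c(c1)[C@H](CO[Si](C)(C)C(C)(C)C)[C@H](c1ccc(O[Si](C(C)C)(C(C)C)C(C)C)c(OC)c1)O2)[C@@H](CO[Si](C)(C)C(C)(C)C)[C@@](COS(=O)(=O)c1ccc(C)cc1)(O)Cc1ccc(O[Si](C(C)C)(C(C)C)C(C)C)c(OC)c1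
F6 | step 21 | 1,2-epoxide derived from tosylate F5 (2-(ArS-methyl)oxirane bearing the DBF carbinol side chain) | O[C@@H](c1cc(OC)c2c(c1)[C@H](CO[Si](C)(C)C(C)(C)C)[C@H](c1ccc(O[Si](C(C)C)(C(C)C)C(C)C)c(OC)c1)O2)[C@@H](CO[Si](C)(C)C(C)(C)C)[C@]1(CO1)Cc1ccc(O[Si](C(C)C)(C(C)C)C(C)C)c(OC)c1
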